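The numbers of this flask are invented.

21 M stood on the board against a charge of 0.80 M, a constant far larger than the charge, and the meeting on this flask began there.

starting material 0.80 M; protic impurity 0.0800 M; time 8.0 h

    starting material ⇌ target + released group (K1 = 21 M, k1 = 0.022 s⁻¹)
    starting material + protic impurity → quenched substrate (k2 = 0.22 M⁻¹ s⁻¹)
    target ⇌ isomer of the product (K3 = 0.37, k3 = 0.036 s⁻¹)

- at 8.0 h, what has stopped the reaction, if anything has (all of the starting material has reacted / it is still moving / forward and back rates have come level)
- target at 8.0 h, in percent of the starting material charged
- isomer of the product at 8.0 h, in percent of the starting material charged

- the reaction counts as stopped when no species that holds the starting material changes by six tenths of a point or more over the second half of the time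
- run time (flask): 8.0 h

The chair noted that the forward half-life of starting material by the release step (0.53 min), its half-life by the quench with protic impurity held at its charge (0.66 min) and the relaxation of target with isomer (0.0867 min) are short against the run, so she proposed balances in place of a clock. The process chemist objected. Starting material falls fast, he said, and the quench needs it, so protic impurity might outlive it.

I took the reckoning, on the chair's assumption and provisionally taking the quench as complete. That leaves 0.720 M to share out. Write A for starting material, P for target, E for isomer and W for released group. Each W came with a P or an E, and E is K3 times P, so the release balance becomes W times W over A equal to the pool constant, K1 times (one plus K3), 28.8 M. Solving the quadratic with A = share minus W gives W = 0.703 M and A = 0.0172 M, which is 2.15% of the charge.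

That answered the objection. With A at this resting state, the impurity decays pseudo-first-order and integrates to an exponential, with half-life 3.06 min, short against the run. I therefore committed to target 64.1% and isomer 23.7%.

The forecast gave forward and back rates have come level, with target 64.1% and isomer 23.7%, holding that “both reversible steps reach equilibrium”.

The simulation of the flask gives forward and back rates have come level, with target 64.1% and isomer 23.7%; target already stood at 64.1% after 0.400 h.

The neighbouring flask holds 0.20 M of starting material with the protic impurity unchanged, which is 0.400 equiv of impurity to starting material. Its share is 0.120 M, and the same 28.8 M gives W = 0.120 M, starting material 4.96 × 10⁻⁴ M, which is 0.248% of its charge, and target 43.6%. The run of the neighbouring flask gives starting material 0.25%, target 43.9% and isomer 16.2%. The impurity half-life reckoned for the neighbouring flask is 106 min, longer than in the first flask, and the neighbouring flask ends with 0.95% of its protic impurity.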